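**Plan**

1. Retrosynthesis: after removal of the 4'-O-MOM group, ring A of the flavanone is cut at C8–C8a and at C5–C6.
2. This leaves a dihydropyranone that already holds O1, C2 with its aryl group, C3, C4=O, C4a, C8a (as an O,S-ketene acetal carbon bearing SMe) and C5 (as a methyl ester carbon), plus the unit C8–C7(=O)–C6(geranyl), which is (E)-geranylacetone.
3. Enabling feature: ring A is a phloroglucinol in which the oxygen-bearing carbons C8a, C7 and C5 alternate with C8, C6 and C4a. It is therefore a masked triketide that can be built at the aromatic oxidation level from a thioester-level carbon, a ketone and an ester, and the geranyl-bearing C6 is the ketone α-carbon lying between C5 and C7.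
4. Forward order: MOM-syringaldehyde plus the bis-silyl dienol ether of methyl acetoacetate gives the (S)-δ-hydroxy-β-keto ester, then the ketene dithioacetal, then ring C (dihydropyranone), then ring A by [3+3] annulation with geranylacetone, then MOM removal.
5. Stereochemistry: C2 is the only stereocentre. It is set in the BINOL–titanium vinylogous Mukaiyama aldol and none of its bonds is broken afterwards. The E alkene is bought with geranylacetone.

Key step: step 7

Assumption: Ti(OiPr)4/(S)-BINOL is taken to give the (5S)-aldol, the usual sense for BINOL–titanium Mukaiyama additions to aromatic aldehydes; if chiral HPLC of 7 shows the opposite sense, (R)-BINOL is used in step 4.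

**Route**

Step 1
Reactants: 1 syringaldehyde (4-hydroxy-3,5-dimethoxybenzaldehyde)
Product: 2 3,5-dimethoxy-4-(methoxymethoxy)benzaldehyde
Conditions: MOMCl, iPr2NEt, CH2Cl2, 0 °C → rt
Reagents that add atoms: chloromethyl methyl ether (MOMCl), COCCl
Why: MOM protection of the phenol by O-alkylation (Williamson type) with a hindered amine base; the aldehyde is inert and the acetal is stable to every basic step that follows.

Step 2
Reactants: 3 methyl acetoacetate
Product: 4 methyl 3-(trimethylsilyloxy)but-2-enoate (E/Z mixture)
Conditions: TMSCl, Et3N, hexane, rt; distillation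
Reagents that add atoms: chlorotrimethylsilane, C[Si](C)(C)Cl
Why: Silyl enol ether formation, in which the enolisable β-keto ester is O-silylated under amine base; this is the first half of the standard preparation of the acetoacetate bis-silyl dienol ether.

Step 3
Reactants: 4 methyl 3-(trimethylsilyloxy)but-2-enoate
Product: 5 1-methoxy-1,3-bis(trimethylsilyloxy)buta-1,3-diene
Conditions: LDA, THF, −78 °C; TMSCl, −78 °C → rt
Reagents that add atoms: chlorotrimethylsilane, C[Si](C)(C)Cl
Why: Kinetic γ-deprotonation of the vinylogous ester by LDA and O-silylation of the dienolate (silyl ketene acetal formation) gives the bis-silyl dienol ether, which is used without chromatography.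

Step 4
Reactants: 2 3,5-dimethoxy-4-(methoxymethoxy)benzaldehyde; 5 1-methoxy-1,3-bis(trimethylsilyloxy)buta-1,3-diene
Product: 7 methyl (5S)-5-[3,5-dimethoxy-4-(methoxymethoxy)phenyl]-5-hydroxy-3-oxopentanoate, via bis-silylated aldol adduct 6 (not isolated)
Conditions: Ti(OiPr)4 (10 mol%), (S)-BINOL (10 mol%), 4 Å MS, THF, −78 °C → rt; then PPTS (cat.), MeOH, 0 °C
Reagents that add atoms: none
Why: Catalytic asymmetric vinylogous Mukaiyama aldol addition, in which the BINOL–titanium Lewis acid binds the aldehyde and leaves one face open to the terminal carbon of the diene, setting C5 as S; mild acidic methanolysis then removes both TMS groups without touching the aryl MOM ether.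

Step 5
Reactants: 7 methyl (5S)-5-[3,5-dimethoxy-4-(methoxymethoxy)phenyl]-5-hydroxy-3-oxopentanoate
Product: 8 methyl (5S)-2-[bis(methylsulfanyl)methylidene]-5-[3,5-dimethoxy-4-(methoxymethoxy)phenyl]-5-hydroxy-3-oxopentanoate
Conditions: K2CO3 (3 equiv), CS2 (1.5 equiv), DMF, 0 °C; MeI (2.1 equiv), 0 °C → rt
Reagents that add atoms: carbon disulfide, S=C=S; iodomethane, CI
Why: α-Oxoketene dithioacetal formation, in which the doubly activated methylene is dithiocarboxylated and the dithiolate is S-methylated twice, while carbonate is too weak a base to ionise the benzylic alcohol.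

Step 6
Reactants: 8 methyl (5S)-2-[bis(methylsulfanyl)methylidene]-5-[3,5-dimethoxy-4-(methoxymethoxy)phenyl]-5-hydroxy-3-oxopentanoate
Product: 9 methyl (2S)-2-[3,5-dimethoxy-4-(methoxymethoxy)phenyl]-6-(methylsulfanyl)-4-oxo-3,4-dihydro-2H-pyran-5-carboxylate
Conditions: DBU (0.1 equiv), CH2Cl2, 0 °C → rt, N2 sweep
Reagents that add atoms: none
Why: Intramolecular oxa-Michael addition–elimination (6-endo-trig, at a push–pull carbon activated by ketone and ester) with loss of methanethiol closes ring C; the benzylic C–O bond is not broken, so the S configuration is kept, and any 9 already formed in step 5 is simply carried along.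

Step 7
Reactants: 9 methyl (2S)-2-[3,5-dimethoxy-4-(methoxymethoxy)phenyl]-6-(methylsulfanyl)-4-oxo-3,4-dihydro-2H-pyran-5-carboxylate; 10 (E)-geranylacetone [(5E)-6,10-dimethylundeca-5,9-dien-2-one]
Product: 12 (2S)-6-geranyl-5,7-dihydroxy-3',5'-dimethoxy-4'-(methoxymethoxy)flavanone, via keto ester 11 (not isolated)
Conditions: LDA (2.3 equiv), 10 (2.2 equiv), THF, −78 °C; add 9, −78 → −40 °C; LDA (2.2 equiv), −78 → 0 °C; AcOH, −78 °C
Reagents that add atoms: none
Why: Proposed new method: the kinetic methyl-side lithium enolate of 10 adds to the doubly activated C6 of 9 (future C8a), the resulting β-keto ester enolate expels methanethiolate (a far better leaving group than the ring alkoxide, so O1 stays) and a second equivalent of enolate removes the now acidic C8 proton of keto ester 11; the added LDA then deprotonates the geranyl-bearing α'-carbon, this carbanion attacks the ester carbonyl, methoxide leaves and double enolisation gives the phloroglucinol ring. The closest known reactions are the [3+3] aromatic annulations of α-oxoketene dithioacetals with ketone enolates, the displacement of methylthio groups from acyl ketene dithioacetals by enolates, and the Michael–Dieckmann sequence of the Staunton–Weinreb annulation on β-alkoxy acceptors. Ring A closes in a 6-(enolendo)-exo-trig Claisen (Dieckmann-type) condensation, which is a favoured mode, and aromatisation makes it irreversible. No stereocentre is formed; C2 is only a spectator and survives as long as C3 is not deprotonated, which the fast conjugate addition at −78 °C, the anionic charge of 11 and of the product, and the cold acetic acid quench are meant to secure. The step needs (a) the methyl-side enolate, secured by kinetic deprotonation with LDA at −78 °C and by the higher reactivity of the unhindered enolate towards the tetrasubstituted acceptor, (b) 1,4-addition instead of attack at C4 or proton abstraction at C3, secured by the ketone/ester double activation of C6, and (c) C- instead of O-acylation in the closure, secured by generating the lithium dianion before warming. Since the second C–C bond can only start from the geranyl-bearing carbon, geranyl ends at C6 between the two free hydroxyls without any protecting group on ring A.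

Step 8
Reactants: 12 (2S)-6-geranyl-5,7-dihydroxy-3',5'-dimethoxy-4'-(methoxymethoxy)flavanone
Product: 13 (2S)-6-[(2E)-3,7-dimethylocta-2,6-dien-1-yl]-5,7-dihydroxy-2-(4-hydroxy-3,5-dimethoxyphenyl)-2,3-dihydro-4H-chromen-4-one (CNP0372687.1)
Conditions: HCl (1.25 M in MeOH), 0 °C → rt
Reagents that add atoms: none
Why: Acid-catalysed cleavage of the aryl MOM acetal (oxocarbenium ion trapped by methanol); short exposure at room temperature should leave the geranyl chain, the free phloroglucinol hydroxyls and the flavanone stereocentre alone.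

**Compound list**

1 | syringaldehyde (4-hydroxy-3,5-dimethoxybenzaldehyde) | COc1cc(C=O)cc(OC)c1O | starting material
2 | 3,5-dimethoxy-4-(methoxymethoxy)benzaldehyde | COCOc1c(OC)cc(C=O)cc1OC | intermediate
3 | methyl acetoacetate | COC(=O)CC(C)=O | starting material
4 | methyl 3-(trimethylsilyloxy)but-2-enoate (E/Z mixture) | COC(=O)C=C(C)O[Si](C)(C)C | intermediate
5 | 1-methoxy-1,3-bis(trimethylsilyloxy)buta-1,3-diene | COC(O[Si](C)(C)C)=CC(=C)O[Si](C)(C)C | intermediate
6 | methyl (5S)-5-[3,5-dimethoxy-4-(methoxymethoxy)phenyl]-3,5-bis(trimethylsilyloxy)pent-2-enoate (enol ether geometry not defined) | COC(=O)C=C(C[C@H](O[Si](C)(C)C)c1cc(OC)c(OCOC)c(OC)c1)O[Si](C)(C)C | intermediate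
7 | methyl (5S)-5-[3,5-dimethoxy-4-(methoxymethoxy)phenyl]-5-hydroxy-3-oxopentanoate | COC(=O)CC(=O)C[C@H](O)c1cc(OC)c(OCOC)c(OC)c1 | intermediate
8 | methyl (5S)-2-[bis(methylsulfanyl)methylidene]-5-[3,5-dimethoxy-4-(methoxymethoxy)phenyl]-5-hydroxy-3-oxopentanoate | COC(=O)C(=C(SC)SC)C(=O)C[C@H](O)c1cc(OC)c(OCOC)c(OC)c1 | intermediate
9 | methyl (2S)-2-[3,5-dimethoxy-4-(methoxymethoxy)phenyl]-6-(methylsulfanyl)-4-oxo-3,4-dihydro-2H-pyran-5-carboxylate | COC(=O)C1=C(SC)O[C@@H](CC1=O)c1cc(OC)c(OCOC)c(OC)c1 | intermediate
10 | (E)-geranylacetone, (5E)-6,10-dimethylundeca-5,9-dien-2-one (isomerically pure E) | CC(=O)CC/C=C(\C)CCC=C(C)C | starting material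
11 | methyl (2S)-6-[(5E)-6,10-dimethyl-2-oxoundeca-5,9-dien-1-yl]-2-[3,5-dimethoxy-4-(methoxymethoxy)phenyl]-4-oxo-3,4-dihydro-2H-pyran-5-carboxylate (present as its lithium enolate) | COC(=O)C1=C(CC(=O)CC/C=C(\C)CCC=C(C)C)O[C@@H](CC1=O)c1cc(OC)c(OCOC)c(OC)c1 | intermediate
12 | (2S)-6-[(2E)-3,7-dimethylocta-2,6-dien-1-yl]-5,7-dihydroxy-2-[3,5-dimethoxy-4-(methoxymethoxy)phenyl]-2,3-dihydro-4H-chromen-4-one | COCOc1c(OC)cc([C@@H]2CC(=O)c3c(cc(O)c(C/C=C(\C)CCC=C(C)C)c3O)O2)cc1OC | intermediate
13 | (2S)-6-[(2E)-3,7-dimethylocta-2,6-dien-1-yl]-5,7-dihydroxy-2-(4-hydroxy-3,5-dimethoxyphenyl)-2,3-dihydro-4H-chromen-4-one | COc1cc([C@@H]2CC(=O)c3c(cc(O)c(C/C=C(\C)CCC=C(C)C)c3O)O2)cc(OC)c1O | target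

**Step count**

Total steps: 8. Longest linear sequence: 7 steps (methyl acetoacetate 3 to 13, steps 2–8).

**Steps most likely to fail**

Step 7 (key step). What may go wrong:
- The enolate may act as a base at C3 of 9, which would trigger retro-oxa-Michael opening of ring C with loss of material and of the configuration at C2.
- The second deprotonation may go to C3 instead of the geranyl-bearing carbon.
- The closure may proceed by O-acylation to a fused pyranone.
- Partial equilibration of the enolate would place geranyl at C8.

Fallback by known chemistry, in which ring A is taken from phloroglucinol and ring C is closed last; it sets out from 2 and returns at 13. Phloroglucinol is treated with two equivalents of MOMCl to give 3,5-bis(methoxymethoxy)phenol F1, which is silylated (TIPSCl, imidazole) to triisopropyl[3,5-bis(methoxymethoxy)phenoxy]silane F2. Directed ortho-lithiation between the two MOM ethers (n-BuLi, THF, 0 °C) and alkylation with geranyl bromide (CuI cat.) should give the 4-geranyl arene F3. A second lithiation at one of the two equivalent free ring positions (s-BuLi, TMEDA, −78 °C) and quench with N-methoxy-N-methylacetamide should give the acetophenone F4, in which the silyloxy group is the only oxygen next to a ring hydrogen. A boron aldol of F4 through its diisopinocampheylboron enolate (Ipc2BCl, Et3N; the enantiomer of the reagent chosen so that the 3R carbinol results) with aldehyde 2 gives the β-hydroxy ketone F5. Buffered TBAF/AcOH frees the phenol to give the phenol–alcohol F6, and an intramolecular Mitsunobu reaction (PPh3, DIAD, THF, 0 °C) closes ring C with inversion to the (2S)-tris-MOM flavanone F7. Acid as in step 8 then removes the three MOM groups and gives 13. Here the regiochemistry rests on the single free phenol and the configuration on the aldol and the inversion.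

Step 6. What may go wrong: base-induced retro-aldol cleavage of 8, retro-oxa-Michael opening of 9 once it has formed, or incomplete closure.

Fallback: the ring is closed at the thiocarbonyl stage, as in the classical route to 2-(methylthio)chromones; it sets out from 7 and returns at 9. Dithiocarboxylation of 7 (CS2, K2CO3, DMF) and S-methylation with one equivalent of MeI gives the β-oxo dithioester F8. On gentle warming with a catalytic tertiary amine the hydroxyl adds to the thiocarbonyl carbon and methanethiol is lost, giving the cyclic thionolactone F9 (enol form). S-Methylation of this vinylogous thioacid (MeI, K2CO3, acetone, 0 °C) should then give 9.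

Step 4. What may go wrong: insufficient facial selectivity with this electron-rich aldehyde, or partial loss of the MOM group during desilylation.

Fallback: the stereocentre is set by ketone reduction instead of aldol addition; it sets out from 2 and returns at 7. Roskamp homologation of 2 (ethyl diazoacetate, NbCl5 cat., CH2Cl2) gives the β-keto ester F10. Asymmetric transfer hydrogenation (RuCl(p-cymene)[(S,S)-TsDPEN], HCO2H/Et3N), which by analogy with acetophenone-type ketones should deliver the S carbinol, gives the β-hydroxy ester F11. A crossed Claisen condensation with excess lithium enolate of methyl acetate (THF, −78 → −30 °C) then gives 7.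

**Further compounds**

F1 | step 7 | 3,5-bis(methoxymethoxy)phenol | COCOc1cc(O)cc(OCOC)c1
F2 | step 7 | triisopropyl[3,5-bis(methoxymethoxy)phenoxy]silane | COCOc1cc(O[Si](C(C)C)(C(C)C)C(C)C)cc(OCOC)c1
F3 | step 7 | {4-[(2E)-3,7-dimethylocta-2,6-dien-1-yl]-3,5-bis(methoxymethoxy)phenoxy}triisopropylsilane | COCOc1cc(O[Si](C(C)C)(C(C)C)C(C)C)cc(OCOC)c1C/C=C(\C)CCC=C(C)C
F4 | step 7 | 1-{3-[(2E)-3,7-dimethylocta-2,6-dien-1-yl]-2,4-bis(methoxymethoxy)-6-[(triisopropylsilyl)oxy]phenyl}ethanone | CC(=O)c1c(OCOC)c(C/C=C(\C)CCC=C(C)C)c(OCOC)cc1O[Si](C(C)C)(C(C)C)C(C)C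
F5 | step 7 | (3R)-1-{3-[(2E)-3,7-dimethylocta-2,6-dien-1-yl]-2,4-bis(methoxymethoxy)-6-[(triisopropylsilyl)oxy]phenyl}-3-[3,5-dimethoxy-4-(methoxymethoxy)phenyl]-3-hydroxypropan-1-one | COCOc1cc(O[Si](C(C)C)(C(C)C)C(C)C)c(C(=O)C[C@@H](O)c2cc(OC)c(OCOC)c(OC)c2)c(OCOC)c1C/C=C(\C)CCC=C(C)C
F6 | step 7 | (3R)-1-{3-[(2E)-3,7-dimethylocta-2,6-dien-1-yl]-6-hydroxy-2,4-bis(methoxymethoxy)phenyl}-3-[3,5-dimethoxy-4-(methoxymethoxy)phenyl]-3-hydroxypropan-1-one | COCOc1cc(O)c(C(=O)C[C@@H](O)c2cc(OC)c(OCOC)c(OC)c2)c(OCOC)c1C/C=C(\C)CCC=C(C)C
F7 | step 7 | (2S)-6-[(2E)-3,7-dimethylocta-2,6-dien-1-yl]-2-[3,5-dimethoxy-4-(methoxymethoxy)phenyl]-5,7-bis(methoxymethoxy)-2,3-dihydro-4H-chromen-4-one | COCOc1c(OC)cc([C@@H]2CC(=O)c3c(cc(OCOC)c(C/C=C(\C)CCC=C(C)C)c3OCOC)O2)cc1OC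
F8 | step 6 | methyl (5S)-5-[3,5-dimethoxy-4-(methoxymethoxy)phenyl]-5-hydroxy-2-[(methylsulfanyl)carbonothioyl]-3-oxopentanoate | COC(=O)C(C(=S)SC)C(=O)C[C@H](O)c1cc(OC)c(OCOC)c(OC)c1
F9 | step 6 | methyl (6S)-6-[3,5-dimethoxy-4-(methoxymethoxy)phenyl]-4-hydroxy-2-thioxo-5,6-dihydro-2H-pyran-3-carboxylate | COC(=O)C1=C(O)C[C@H](OC1=S)c1cc(OC)c(OCOC)c(OC)c1
F10 | step 4 | ethyl 3-[3,5-dimethoxy-4-(methoxymethoxy)phenyl]-3-oxopropanoate | CCOC(=O)CC(=O)c1cc(OC)c(OCOC)c(OC)c1
F11 | step 4 | ethyl (3S)-3-[3,5-dimethoxy-4-(methoxymethoxy)phenyl]-3-hydroxypropanoate | CCOC(=O)C[C@H](O)c1cc(OC)c(OCOC)c(OC)c1
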